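## Structural features

The target is a diaryl ether of two hexasubstituted benzene rings with no ring fusion and no stereocentre, so no stereocentres adjoin; rotation about the two aryl–oxygen bonds is taken to be fast. Ring A is a methyl benzoate (C1) with hydroxyls at C2 and C4, methyls at C3 and C6 and the ether oxygen at C5, that is, the commercial β-orcinol ester oxygenated at its one free carbon. Ring B carries, going round from the ether carbon C1', a formyl group (C2'), a hydroxyl (C3'), chlorine (C4'), a methyl (C5') and a free carboxylic acid (C6'). The fragile groups are the salicylaldehyde unit (oxidation, condensation), the aryl chloride (lost on hydrogenolysis) and the free acid, which sits ortho to the ether and could lactonise onto the C4 hydroxyl of ring A. The two carboxyl groups must also be told apart, one kept as the methyl ester and one set free. The real difficulty is the ether C–O bond, which has four ortho substituents and joins an electron-rich ring to a fully substituted one, so intermolecular aryl–oxygen coupling is poorly suited. The key step exploits the pattern in ring B where the C3' hydroxyl is meta to the C1' ether oxygen with C2' between them: C3' can come from carbon monoxide, C1' and C2' from a terminal ynol ether, and C6', C5', C4' from a vinylcarbene. The ether oxygen is then bonded to an sp carbon before ring B exists.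

## Logic of the disconnections

26 to 25: the two benzyl–oxygen bonds and the tert-butyl–oxygen bond are cut. The ring-A phenols must be masked because free phenols would acylate the ketene of the key step, and the ring-B carboxyl must be an ester distinct from the methyl ester. The forward step needs one reagent that removes all three groups without touching the methyl ester, the aldehyde or the aryl chloride, which excludes hydrogenolysis.

25 to 23: the C2'–CHO bond is cut. C2' is the only C–H on rings A and B and lies ortho to the free C3' hydroxyl, so the formyl group can be added last by a phenol-directed formylation. Leaving C2' as C–H is also what allows the alkyne partner to be terminal. The forward step must formylate a hindered position on a ring deactivated by the para ester.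

23 to 17, 18 and 12: three ring-B bonds are cut, C3'–C2', C3'–C4' and C1'–C6'. This removes the whole chlorinated ring and avoids ever forming the tetra-ortho-substituted aryl–O–aryl bond between two arenes. The gain is large: a two-step diazo ester, a gas and an ynol ether. The forward step must capture 18 faster than the carbene is lost in other ways, and must join the ketene carbonyl carbon to the unsubstituted alkyne carbon.

12 to 9, and 9 to 6 and 7: the O–C(sp) bond is traced to addition of the phenoxide of 6 to a two-carbon unit from 7, followed by loss of both chlorines. The demand is a strong base used in the presence of the methyl ester, which relies on the shielding of that ester by its two ortho substituents.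

6 to 4, 3 and 1: the C5–O bond is traced through the formate 5 to a C5–CHO bond and then to the C5–H of 1. C5 is the only free position of 1, so formylation has no regiochemical choice, and oxygen insertion after benzylation gives 6 with the other two oxygens already differentiated.

17 to 15, and 15 to 13 and 14: the C3=C4 double bond is traced to a dehydration and the C2–C3 bond to an aldol addition. Both starting materials are commercial. The demands are a cold quench (the chlorohydrin alkoxide can close to an epoxide) and elimination towards the chloromethyl arm.

## Other disconnections considered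

Alternative 1: The cut is the ring-A C5–O bond, formed intramolecularly from benzophenone A1, in which a ketone links C5 of ring A to C6' of ring B. Anodic oxidation of A1 would make the ring-B hydroxyl ortho to the ketone attack C5 and give the racemic spiro grisadienedione A2. Acyl migration to the neighbouring oxygen would give depsidone A3, and opening of its lactone would release the ring-B carboxyl and the C4 hydroxyl.
- In its favour: the ether bond is closed intramolecularly in a five-membered ring, which overcomes the steric problem. Oxidative spirocyclisation of hydroxybenzophenones and the rearrangement of grisadienediones to depsidones are established reaction types, so on precedent this alternative is better than the chosen plan. Ring A enters as 1 with no separate oxygenation of C5, which is also better.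
- Against it: A1 is a ketone flanked by four ortho substituents and must be made by acylating the hindered C5 of 1. Three phenols compete at the anode. After the key step there remain the acyl shift, lactone opening, cleavage of a methyl ether that is para (not ortho) to the carboxyl and so has no chelation help, and the same late formylation at C2'.
- Comparison: the stereocentre of A2 is irrelevant to both plans. On the late formylation the two are equal. On convergence and on steps after the key step (about five against two) the chosen plan is better.

Alternative 2: The cut is in ring A, at C1–C6 and C2–C3. Malonate A6 would add to the β-carbon of aryloxy enone A5 (made from ring-B phenol A4), and the ethyl α-carbon would then acylate a malonate ester to close dione A7, which must be dehydrogenated to the resorcinol.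
- In its favour: Michael–Claisen annulation and dehydrogenation of dihydroresorcinols are classical, so on precedent it is better than the chosen plan. The ether C–O bond is made at an sp3 carbon, which avoids the hindered aryl–oxygen coupling as well as the chosen plan does (equal).
- Against it: A4 is itself a pentasubstituted chlorinated phenol, so the ring-B problem is only moved. A5 is a poor acceptor, with a donor oxygen on its α-carbon and a methyl on its β-carbon. The bis-enol form of A7 is an aryl ether of an arene hydrate: ionisation at C5 would give a dihydroxy-stabilised arenium ion that loses a proton to give 1 and A4. Aromatisation by loss of the aryloxy group therefore competes with dehydrogenation at the step meant to finish ring A.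
- Comparison: step count is similar or higher once A4 is included, and the late formylation and deprotection remain (equal). The chosen plan is better on the security of the ether linkage.

Alternative 3: The cut is in ring B, at C1'–C2' and C5'–C6'. Pyrone A8 and aryloxypropiolate A9 would undergo [4+2] cycloaddition followed by decarboxylative retro-[4+2], giving the fully substituted diaryl ether A10.
- In its favour: the formyl group arrives in the cycloaddition, so one global Lewis-acid deprotection would finish the synthesis (the methyl ether is ortho to the aldehyde and cleaves with chelation help). That is one step fewer after the key step, which is better than the chosen plan. The push–pull alkyne is polarity-matched to the pyrone termini, so the regiochemistry is at least as well founded as in the chosen plan. A9 is more robust than terminal ynol ether 12 and could come from acetylide 11 by C-acylation, also better.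
- Against it: a tetrasubstituted pyrone and a disubstituted alkyne must form both new bonds between fully substituted carbons in a bimolecular step. That calls for temperatures at which the tert-butyl ester and the formyl vinylogous ester of A8 are at risk. A8 also needs its own synthesis with chlorination at C5.
- Comparison: the reaction type is known, which the chosen key step is not. In the chosen plan the first bond forms at a terminal alkyne carbon and the congested bonds form intramolecularly. Total step count is about equal.

Key step: step 8

Remarks on the chemistry: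
- Ring A is numbered from the ester carbon (C1); ring B from the ether carbon (C1').
- Precursors 12 and 17 and benzannulation product 23 map atom for atom onto the target, and no structure needed correction.
- 17 is drawn as the E isomer, but an E/Z mixture would serve, because the alkene geometry is erased on aromatisation.
- Zerovalent palladium is chosen over Co2(CO)8, which would bind the terminal alkyne of 12 as its hexacarbonyldicobalt complex.
- 12 and 17 are handled as cold solutions and used promptly.

## Route

Step 1
Reactants: 1 methyl 2,4-dihydroxy-3,6-dimethylbenzoate (atraric acid)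
Product: 3 methyl 5-formyl-2,4-dihydroxy-3,6-dimethylbenzoate, via α-chloro ether 2 (not isolated)
Conditions: Cl2CHOMe, TiCl4, CH2Cl2, 0 °C; then H2O
Reagents that add atoms: dichloromethyl methyl ether, COC(Cl)Cl; water, O
Why: Rieche formylation; titanium bound to the C4 phenoxide delivers the electrophile to C5, the only free ring position and ortho/para to both hydroxyls, and aqueous work-up hydrolyses the α-chloro ether to the aldehyde.

Step 2
Reactants: 3 methyl 5-formyl-2,4-dihydroxy-3,6-dimethylbenzoate
Product: 4 methyl 2,4-bis(benzyloxy)-5-formyl-3,6-dimethylbenzoate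
Conditions: BnBr, K2CO3, DMF, 60 °C
Reagents that add atoms: benzyl bromide, BrCc1ccccc1
Why: Williamson etherification; warm DMF is needed because each phenol is hydrogen-bonded to a carbonyl group, and the ester and aldehyde are inert to carbonate.

Step 3
Reactants: 4 methyl 2,4-bis(benzyloxy)-5-formyl-3,6-dimethylbenzoate
Product: 6 methyl 2,4-bis(benzyloxy)-5-hydroxy-3,6-dimethylbenzoate, via aryl formate 5 (not isolated)
Conditions: mCPBA, CH2Cl2, 0 °C to rt; then K2CO3, MeOH, rt
Reagents that add atoms: 3-chloroperbenzoic acid, OOC(=O)c1cccc(Cl)c1
Why: Baeyer–Villiger (Dakin-type) oxidation; the aryl group, ortho and para to benzyloxy groups, should migrate in preference to hydride, and methanolysis then cleaves the formate without touching the hindered methyl ester.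

Step 4
Reactants: 6 methyl 2,4-bis(benzyloxy)-5-hydroxy-3,6-dimethylbenzoate; 7 trichloroethylene
Product: 9 methyl 2,4-bis(benzyloxy)-5-{[(E)-1,2-dichloroethenyl]oxy}-3,6-dimethylbenzoate, via dichloroacetylene 8 (not isolated)
Conditions: K2CO3, DMF, 70 °C (excess 7, closed vessel)
Reagents that add atoms: none
Why: Base-induced elimination from 7 gives dichloroacetylene only at low stationary concentration in excess 7, and anti addition of the phenoxide gives the (E)-dichlorovinyl ether, the established entry to aryl dichlorovinyl ethers.

Step 5
Reactants: 9 methyl 2,4-bis(benzyloxy)-5-{[(E)-1,2-dichloroethenyl]oxy}-3,6-dimethylbenzoate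
Product: 12 methyl 2,4-bis(benzyloxy)-5-(ethynyloxy)-3,6-dimethylbenzoate, via chloroethynyl ether 10 (not isolated), via lithium acetylide 11 (not isolated)
Conditions: n-BuLi (2.1 equiv), THF, −78 °C; sat. aq. NH4Cl, −78 °C
Reagents that add atoms: none
Why: Known conversion of dichlorovinyl ethers to ynol ethers: deprotonation and β-elimination of chloride give 10, chlorine–lithium exchange gives 11, and protonation gives 12. Both steps should be much faster at −78 °C than attack on the methyl ester, which is shielded by two ortho substituents like a mesitoate.

Step 6
Reactants: 13 tert-butyl diazoacetate; 14 chloroacetone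
Product: 15 tert-butyl 4-chloro-2-diazo-3-hydroxy-3-methylbutanoate (racemic)
Conditions: LDA (LiN(iPr)2), THF, −78 °C; AcOH, −78 °C
Reagents that add atoms: none
Why: Aldol-type addition of the lithiated diazo ester to the ketone; the cold acidic quench keeps the chlorohydrin alkoxide from closing to an epoxide, and the new stereocentre is racemic and is removed in step 7.

Step 7
Reactants: 15 tert-butyl 4-chloro-2-diazo-3-hydroxy-3-methylbutanoate
Product: 17 tert-butyl (E)-4-chloro-2-diazo-3-methylbut-3-enoate, via dichlorophosphate ester 16 (not isolated)
Conditions: POCl3, Et3N, CH2Cl2, 0 °C to rt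
Reagents that add atoms: none
Why: Dehydration of a β-hydroxy-α-diazo ester through its dichlorophosphate, the standard route to vinyldiazoacetates. Elimination should favour the more acidic chloromethyl hydrogens and give the trisubstituted chloroalkene, with chlorine anti to the bulky diazo ester arm.

Step 8
Reactants: 17 tert-butyl (E)-4-chloro-2-diazo-3-methylbut-3-enoate; 12 methyl 2,4-bis(benzyloxy)-5-(ethynyloxy)-3,6-dimethylbenzoate; 18 carbon monoxide
Product: 23 tert-butyl 6-[2,4-bis(benzyloxy)-5-(methoxycarbonyl)-3,6-dimethylphenoxy]-3-chloro-4-hydroxy-2-methylbenzoate, via vinylketene 19 (not isolated), via vinylcyclobutenone 20 (not isolated), via dienylketene 21 (not isolated), via cyclohexadienone 22 (not isolated)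
Conditions: Pd2(dba)3 (cat.), CO (3 bar), toluene, 50 °C, slow addition of 17; then 110 °C
Reagents that add atoms: none
Why: Proposed new method: zerovalent palladium should decompose 17 to a palladium vinylcarbene that takes up CO and releases ketene 19 (the known metal-catalysed carbonylation of diazo esters), and 19 should then enter a Danheiser benzannulation with alkoxyalkyne 12; these two known reaction types have not been run together. The electrophilic ketene carbonyl carbon should bond to the unsubstituted, nucleophilic carbon of 12 and the ester-bearing carbon to the aryloxy carbon, as directed by donation from the ether oxygen, giving cyclobutenone 20 by [2+2] cycloaddition. Four-electron conrotatory opening of 20 gives dienylketene 21, and ring B closes by six-electron disrotatory electrocyclisation between the ketene carbon and the chlorovinyl carbon, followed by enolisation of dienone 22. The ring opening is reversible, so only the isomer with the chlorovinyl group turned towards the ketene arm drains to product. No stereocentre survives: the quaternary carbon of 20 and the CHCl carbon of 22 are lost on opening and aromatisation, which is why either alkene geometry of 17 serves. CO pressure and slow addition of 17 should keep carbonylation ahead of cyclopropenation of 12, carbene dimerisation and dipolar cycloaddition. The bulky tert-butyl ester is chosen to disfavour the competing oxadiene [4+2] mode of 19.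

Step 9
Reactants: 23 tert-butyl 6-[2,4-bis(benzyloxy)-5-(methoxycarbonyl)-3,6-dimethylphenoxy]-3-chloro-4-hydroxy-2-methylbenzoate
Product: 25 tert-butyl 6-[2,4-bis(benzyloxy)-5-(methoxycarbonyl)-3,6-dimethylphenoxy]-3-chloro-5-formyl-4-hydroxy-2-methylbenzoate, via hydroxymethyl phenol 24 (not isolated)
Conditions: MgCl2, Et3N, (CH2O)n, MeCN, reflux
Reagents that add atoms: paraformaldehyde (as formaldehyde), C=O
Why: Casiraghi–Skattebøl magnesium-mediated ortho-formylation; the magnesium phenoxide delivers formaldehyde to C2', the only free ortho carbon (the other bears chlorine), and a second formaldehyde oxidises the hydroxymethyl intermediate by hydride transfer. The mild basic medium spares the tert-butyl ester and the benzyl ethers.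

Step 10
Reactants: 25 tert-butyl 6-[2,4-bis(benzyloxy)-5-(methoxycarbonyl)-3,6-dimethylphenoxy]-3-chloro-5-formyl-4-hydroxy-2-methylbenzoate
Product: 26 3-chloro-5-formyl-4-hydroxy-6-[2,4-dihydroxy-5-(methoxycarbonyl)-3,6-dimethylphenoxy]-2-methylbenzoic acid (CNP0210944.0)
Conditions: BCl3, C6HMe5, CH2Cl2, −78 to 0 °C; then H2O
Reagents that add atoms: none
Why: Lewis-acid debenzylation of aryl benzyl ethers with pentamethylbenzene as cation scavenger; the same reagent should ionise the tert-butyl ester on warming to 0 °C. The methyl ester, aldehyde and aryl chloride should survive at this temperature, and hydrogenolysis is avoided because of the chloride and the aldehyde.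

## Compound list

1 | methyl 2,4-dihydroxy-3,6-dimethylbenzoate (atraric acid) | COC(=O)c1c(C)cc(O)c(C)c1O | starting material
2 | methyl 5-[chloro(methoxy)methyl]-2,4-dihydroxy-3,6-dimethylbenzoate (racemic, titanium-bound) | COC(=O)c1c(C)c(C(Cl)OC)c(O)c(C)c1O | intermediate (not isolated)
3 | methyl 5-formyl-2,4-dihydroxy-3,6-dimethylbenzoate | COC(=O)c1c(C)c(C=O)c(O)c(C)c1O | intermediate
4 | methyl 2,4-bis(benzyloxy)-5-formyl-3,6-dimethylbenzoate | COC(=O)c1c(C)c(C=O)c(OCc2ccccc2)c(C)c1OCc3ccccc3 | intermediate
5 | methyl 2,4-bis(benzyloxy)-5-(formyloxy)-3,6-dimethylbenzoate | COC(=O)c1c(C)c(OC=O)c(OCc2ccccc2)c(C)c1OCc3ccccc3 | intermediate (not isolated)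
6 | methyl 2,4-bis(benzyloxy)-5-hydroxy-3,6-dimethylbenzoate | COC(=O)c1c(C)c(O)c(OCc2ccccc2)c(C)c1OCc3ccccc3 | intermediate
7 | trichloroethylene | ClC=C(Cl)Cl | starting material
8 | dichloroacetylene | ClC#CCl | intermediate (not isolated)
9 | methyl 2,4-bis(benzyloxy)-5-{[(E)-1,2-dichloroethenyl]oxy}-3,6-dimethylbenzoate | COC(=O)c1c(C)c(O/C(Cl)=C\Cl)c(OCc2ccccc2)c(C)c1OCc3ccccc3 | intermediate
10 | methyl 2,4-bis(benzyloxy)-5-[(chloroethynyl)oxy]-3,6-dimethylbenzoate | COC(=O)c1c(C)c(OC#CCl)c(OCc2ccccc2)c(C)c1OCc3ccccc3 | intermediate (not isolated)
11 | {[2,4-bis(benzyloxy)-5-(methoxycarbonyl)-3,6-dimethylphenoxy]ethynyl}lithium | COC(=O)c1c(C)c(OC#C[Li])c(OCc2ccccc2)c(C)c1OCc3ccccc3 | intermediate (not isolated)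
12 | methyl 2,4-bis(benzyloxy)-5-(ethynyloxy)-3,6-dimethylbenzoate | COC(=O)c1c(C)c(OC#C)c(OCc2ccccc2)c(C)c1OCc3ccccc3 | intermediate
13 | tert-butyl diazoacetate | [N-]=[N+]=CC(=O)OC(C)(C)C | starting material
14 | chloroacetone | CC(=O)CCl | starting material
15 | tert-butyl 4-chloro-2-diazo-3-hydroxy-3-methylbutanoate (racemic) | CC(O)(CCl)C(=[N+]=[N-])C(=O)OC(C)(C)C | intermediate
16 | tert-butyl 4-chloro-3-[(dichlorophosphoryl)oxy]-2-diazo-3-methylbutanoate (racemic) | CC(CCl)(OP(=O)(Cl)Cl)C(=[N+]=[N-])C(=O)OC(C)(C)C | intermediate (not isolated)
17 | tert-butyl (E)-4-chloro-2-diazo-3-methylbut-3-enoate | Cl/C=C(\C)C(=[N+]=[N-])C(=O)OC(C)(C)C | intermediate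
18 | carbon monoxide | [C-]#[O+] | starting material
19 | tert-butyl (3E)-4-chloro-3-methyl-2-(oxomethylidene)but-3-enoate (vinylketene) | Cl/C=C(\C)C(=C=O)C(=O)OC(C)(C)C | intermediate (not isolated)
20 | tert-butyl 2-[2,4-bis(benzyloxy)-5-(methoxycarbonyl)-3,6-dimethylphenoxy]-1-[(E)-1-chloroprop-1-en-2-yl]-4-oxocyclobut-2-ene-1-carboxylate (racemic) | COC(=O)c1c(C)c(OC2=CC(=O)C2(/C(C)=C/Cl)C(=O)OC(C)(C)C)c(OCc3ccccc3)c(C)c1OCc4ccccc4 | intermediate (not isolated)
21 | tert-butyl 3-[2,4-bis(benzyloxy)-5-(methoxycarbonyl)-3,6-dimethylphenoxy]-2-[(E)-1-chloroprop-1-en-2-yl]-5-oxopenta-2,4-dienoate (chlorovinyl group cis to the ketene arm) | COC(=O)c1c(C)c(OC(\C=C=O)=C(\C(C)=C\Cl)C(=O)OC(C)(C)C)c(OCc3ccccc3)c(C)c1OCc4ccccc4 | intermediate (not isolated)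
22 | tert-butyl 6-[2,4-bis(benzyloxy)-5-(methoxycarbonyl)-3,6-dimethylphenoxy]-3-chloro-2-methyl-4-oxocyclohexa-1,5-diene-1-carboxylate (racemic) | COC(=O)c1c(C)c(OC2=CC(=O)C(Cl)C(C)=C2C(=O)OC(C)(C)C)c(OCc3ccccc3)c(C)c1OCc4ccccc4 | intermediate (not isolated)
23 | tert-butyl 6-[2,4-bis(benzyloxy)-5-(methoxycarbonyl)-3,6-dimethylphenoxy]-3-chloro-4-hydroxy-2-methylbenzoate | COC(=O)c1c(C)c(Oc2cc(O)c(Cl)c(C)c2C(=O)OC(C)(C)C)c(OCc3ccccc3)c(C)c1OCc4ccccc4 | intermediate
24 | tert-butyl 6-[2,4-bis(benzyloxy)-5-(methoxycarbonyl)-3,6-dimethylphenoxy]-3-chloro-4-hydroxy-5-(hydroxymethyl)-2-methylbenzoate (as magnesium alkoxide) | COC(=O)c1c(C)c(Oc2c(CO)c(O)c(Cl)c(C)c2C(=O)OC(C)(C)C)c(OCc3ccccc3)c(C)c1OCc4ccccc4 | intermediate (not isolated)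
25 | tert-butyl 6-[2,4-bis(benzyloxy)-5-(methoxycarbonyl)-3,6-dimethylphenoxy]-3-chloro-5-formyl-4-hydroxy-2-methylbenzoate | COC(=O)c1c(C)c(Oc2c(C=O)c(O)c(Cl)c(C)c2C(=O)OC(C)(C)C)c(OCc3ccccc3)c(C)c1OCc4ccccc4 | intermediate
26 | 3-chloro-5-formyl-4-hydroxy-6-[2,4-dihydroxy-5-(methoxycarbonyl)-3,6-dimethylphenoxy]-2-methylbenzoic acid (CNP0210944.0) | COC(=O)c1c(C)c(Oc2c(C=O)c(O)c(Cl)c(C)c2C(=O)O)c(O)c(C)c1O | target

## Step count and least certain steps

Total: 10 steps. Longest linear sequence: 8 steps (steps 1 to 5, then 8, 9, 10, from 1); the diazo ester branch (steps 6 and 7) joins at step 8.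

**Step 8 (key step, proposed new method).**
- What may go wrong: carbene transfer to the alkyne (cyclopropenation) or carbene dimerisation may outrun CO capture. 17 may cyclise to a pyrazole before the metal engages it. Ketene 19 may react through its ester carbonyl as an oxadiene, or as a carbon diene, instead of by [2+2]. The opening of 20 may turn the chlorovinyl group outward and return only slowly. Excess ketene may acylate the product phenol; a mild methanolysis on work-up would undo that.
- Fallback with known chemistry, setting out from 13 and 12 and returning at 19 and so at 23: the same ketene is generated by Wolff rearrangement, as in the diazo ketone form of the Danheiser benzannulation.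
  - (E)-3-chloro-2-methylprop-2-enal F1 is made from commercial 3-(dimethylamino)-2-methylprop-2-enal with oxalyl chloride and aqueous hydrolysis.
  - DBU-catalysed aldol addition of 13 to F1 gives tert-butyl (E)-5-chloro-2-diazo-3-hydroxy-4-methylpent-4-enoate F2.
  - Dess–Martin oxidation gives tert-butyl (E)-5-chloro-2-diazo-4-methyl-3-oxopent-4-enoate F3.
  - Irradiation of F3 with 12, then heating, makes the chlorovinyl group migrate to the carbene carbon to give 19, which continues to 23.
  - This removes the metal carbene and CO from the problem, but not the oxadiene risk of 19.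

**Step 5.**
- What may go wrong: n-BuLi may add to the methyl ester or metalate the C6 methyl before the elimination and exchange are complete. The terminal ynol ether may hydrate or oligomerise during isolation.
- Fallback from 6, returning at 12, with no organolithium:
  - Transvinylation of 6 with vinyl acetate under [Ir(cod)Cl]2 and Na2CO3 gives methyl 2,4-bis(benzyloxy)-5-(ethenyloxy)-3,6-dimethylbenzoate F4.
  - Addition of Br2 at −78 °C gives methyl 2,4-bis(benzyloxy)-5-(1,2-dibromoethoxy)-3,6-dimethylbenzoate F5.
  - Twofold dehydrobromination with KOtBu in THF gives 12.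

**Step 7.**
- What may go wrong: elimination may run towards the methyl group and give the isomeric chloromethyl alkene. The product may also cyclise to a pyrazole on standing.

**Step 9.**
- What may go wrong: electrophilic substitution may be sluggish at a carbon flanked by two oxygen substituents on a ring deactivated by the para ester, and the hydroxymethyl intermediate may condense onward.
- Fallback from 23, returning at 25, replacing the slow substitution by a halogenation and a metal exchange:
  - Iodination with N-iodosuccinimide gives tert-butyl 6-[2,4-bis(benzyloxy)-5-(methoxycarbonyl)-3,6-dimethylphenoxy]-3-chloro-4-hydroxy-5-iodo-2-methylbenzoate F6.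
  - Deprotonation with MeMgCl, iodine–magnesium exchange with iPrMgCl·LiCl at −20 °C and a DMF quench give 25.

## Further compounds

F1 | step 8 | (E)-3-chloro-2-methylprop-2-enal | Cl/C=C(\C)C=O
F2 | step 8 | tert-butyl (E)-5-chloro-2-diazo-3-hydroxy-4-methylpent-4-enoate (racemic) | Cl/C=C(\C)C(O)C(=[N+]=[N-])C(=O)OC(C)(C)C
F3 | step 8 | tert-butyl (E)-5-chloro-2-diazo-4-methyl-3-oxopent-4-enoate | Cl/C=C(\C)C(=O)C(=[N+]=[N-])C(=O)OC(C)(C)C
F4 | step 5 | methyl 2,4-bis(benzyloxy)-5-(ethenyloxy)-3,6-dimethylbenzoate | COC(=O)c1c(C)c(OC=C)c(OCc2ccccc2)c(C)c1OCc3ccccc3
F5 | step 5 | methyl 2,4-bis(benzyloxy)-5-(1,2-dibromoethoxy)-3,6-dimethylbenzoate (racemic) | COC(=O)c1c(C)c(OC(Br)CBr)c(OCc2ccccc2)c(C)c1OCc3ccccc3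
F6 | step 9 | tert-butyl 6-[2,4-bis(benzyloxy)-5-(methoxycarbonyl)-3,6-dimethylphenoxy]-3-chloro-4-hydroxy-5-iodo-2-methylbenzoate | COC(=O)c1c(C)c(Oc2c(I)c(O)c(Cl)c(C)c2C(=O)OC(C)(C)C)c(OCc3ccccc3)c(C)c1OCc4ccccc4
A1 | alternative 1 | methyl 5-(3-chloro-6-hydroxy-4-methoxy-2-methylbenzoyl)-2,4-dihydroxy-3,6-dimethylbenzoate | COC(=O)c1c(C)c(C(=O)c2c(O)cc(OC)c(Cl)c2C)c(O)c(C)c1O
A2 | alternative 1 | racemic grisadienedione (spiro benzofuran-3-one cyclohexadienone) | COC(=O)C1=C(C)C2(Oc3cc(OC)c(Cl)c(C)c3C2=O)C(O)=C(C)C1=O
A3 | alternative 1 | depsidone (seven-membered lactone between the ring-B carboxyl and the C4 oxygen of ring A) | COC(=O)c1c(C)c2Oc3cc(OC)c(Cl)c(C)c3C(=O)Oc2c(C)c1O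
A4 | alternative 2 | tert-butyl 4-(benzyloxy)-3-chloro-6-hydroxy-2-methylbenzoate | Oc1cc(OCc2ccccc2)c(Cl)c(C)c1C(=O)OC(C)(C)C
A5 | alternative 2 | tert-butyl 4-(benzyloxy)-3-chloro-2-methyl-6-[(4-oxohex-2-en-3-yl)oxy]benzoate (either alkene geometry) | CCC(=O)C(=CC)Oc1cc(OCc2ccccc2)c(Cl)c(C)c1C(=O)OC(C)(C)C
A6 | alternative 2 | dimethyl malonate | COC(=O)CC(=O)OC
A7 | alternative 2 | methyl 5-aryloxy-3,6-dimethyl-2,4-dioxocyclohexane-1-carboxylate (mixture of epimers and enol tautomers) | COC(=O)C1C(C)C(Oc2cc(OCc3ccccc3)c(Cl)c(C)c2C(=O)OC(C)(C)C)C(=O)C(C)C1=O
A8 | alternative 3 | 5-chloro-3-formyl-4-methoxy-6-methyl-2H-pyran-2-one | Cc1oc(=O)c(C=O)c(OC)c1Cl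
A9 | alternative 3 | methyl 2,4-bis(benzyloxy)-5-[(3-tert-butoxy-3-oxoprop-1-yn-1-yl)oxy]-3,6-dimethylbenzoate | COC(=O)c1c(C)c(OC#CC(=O)OC(C)(C)C)c(OCc2ccccc2)c(C)c1OCc3ccccc3
A10 | alternative 3 | fully substituted diaryl ether (target as tert-butyl ester, methyl ether and dibenzyl ether) | COC(=O)c1c(C)c(Oc2c(C=O)c(OC)c(Cl)c(C)c2C(=O)OC(C)(C)C)c(OCc3ccccc3)c(C)c1OCc4ccccc4
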